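The vessel is stirred, at constant volume and temperature, and receives equal charges of G and E, in a different order of addition for each flask.

    G + E → X + D (k1 = 35 /M/min)
    X ⇌ L (K2 = 2.2, k2 = 0.0039 /min)
    E → Q (k3 = 0.023 /min)
    G + X → G.X (k4 = 0.12 /M/min)

| setting | alpha | eta | theta |
|---|---|---|---|
| G | 0.050 M | 0.050 M (fed, over 40 min) | 0.050 M |
| E | 0.0500 M (fed, over 40 min) | 0.0500 M | 0.0500 M |
| time | 1.0 h | 1.0 h | 1.0 h |
| remark | all else is in the flask from the start; the feed brings no volume worth counting | all else is in the flask from the start; the feed brings no volume worth counting | everything together at the start |

- percentages count the G that a species holds: one G.X counts as two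
- run time (alpha): 1.0 h

- the best flask by amount of X, in percent of the G charged; "all alike" if 1.5 percentage points covers them all (alpha / eta / theta / all alike)
- amount of X at the end, in percent of the G charged, alpha
- amount of X at the end, in percent of the G charged, eta
- amount of X at the end, in percent of the G charged, theta

My own reckoning adds the steps one at a time.

1. Coupling by itself brings X to 100 percent in each flask.

2. Now E also decays to Q. E splits between the two paths as G against the break-even concentration of G, g* = 6.57 × 10⁻⁴ M, at which E goes equally to X and Q (a selectivity factor in concentration units). Hence Q = g* ln(G at the start / G now). Each E lost strands one G, so in theta and alpha about 0.00285 M, then on a second pass g = 0.00188 M, stays uncoupled. In eta, G arriving stands near 7.14 × 10⁻⁴ M, close to g*, so at the start of the feed E goes about as fast to Q as to X. Taking each G fed as coupled at once, this reckoning brings E to zero at t = 28.4 min, and the share of G coupled is then 70.9%.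

3. Now X relaxes toward L, with rate 0.00567 /min and a final X share of 31.2%. Over the mean age of X, the surviving fractions are 86.0% in alpha, 84.3% in eta and 80.2% in theta.

4. Last, G takes X, a small correction: 6.00% in alpha, with mean G and the mean share of X over the feed each taken at 0.5 of the charge, 3.49% in eta and 1.36% in theta.

The products give alpha 77.8%, eta 57.7% and theta 76.1%, so the best is alpha.

The forecast names alpha, with 76.8%, 54% and 75.4%; of eta it says “E sits unreacted and decays while G trickles in”.

The simulation gives 77.4%, 54.9% and 75.7%, and alpha leads.

Eta ends with 0.0159 M of Q and alpha with 0.00239 M. Striking out the decay of E turns the alpha-minus-eta difference from 23 percentage points to −4.5 points, the largest single effect among the steps struck out. The alpha answer moves 5 points once E falls to 0.0459 M or G rises to 0.0544 M, so a forecast on those charges would have to change. In the neighbour flask, alpha with 0.20 M of G, G stands far above g*, and the law gives Q = 1.89 × 10⁻⁴ M. The simulation holds 1.95 × 10⁻⁴ M.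

(All constants were set for the occasion; the rest is arithmetic.)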